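**Retrosynthetic overview**
- The 4-substituted furan-2(5H)-one ring is treated as a masked 3-substituted furan (borohydride reduction back to a hydroxybutenolide, then singlet oxygen back to the furan), so the target reduces to a 3-furyl diol.
- The strategy rests on the trisubstituted alkene C(CH2OH)(C16 chain)=CH–CH2–CH(OH). Its hydroxymethyl oxygen is cis to the vinyl hydrogen and the chain is cis to the CH2–CH(OH) arm, which is the pattern left by anti addition of R–Mg across a 2-alkyn-1-ol through a five-membered O–C–C=C–Mg chelate. The C(sp2)–CH2 bond to the homofarnesyl chain is therefore disconnected.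
- The C9 alkynol comes from 3-furaldehyde by catalytic enantioselective propargylation (sets the only stereocentre, R), silylation and hydroxymethylation of the alkyne.
- The C16 Grignard reagent comes from (2E,6E)-farnesol by oxidation, methylenation, terminal hydroboration and bromination.
- Ring order: no ring is built. The furan is bought and is converted into the butenolide in the last two steps.

Key step: step 9

Assumption: the (R)-enantiomer of the chiral phosphoric acid is taken to give the (R)-carbinol, as it does with aromatic aldehydes; if the sense is opposite for the 3-furyl aldehyde, the (S)-acid is used instead.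

**Route**

Step 1
Reactants: 1 3-furaldehyde; 2 allenylboronic acid pinacol ester
Product: 4 (R)-1-(furan-3-yl)but-3-yn-1-ol, via pinacol borate ester 3 (not isolated)
Conditions: (R)-TRIP phosphoric acid [(R)-3,3'-bis(2,4,6-triisopropylphenyl)-1,1'-binaphthyl-2,2'-diyl hydrogen phosphate] (5 mol%), 4 Å MS, toluene, –20 °C; aq. NaHCO3 work-up
Reagents that add atoms: none
Why: Chiral Brønsted acid-catalysed propargylation (SE2' addition of the allenylboronate through a six-membered chair transition state, with the acid hydrogen-bonded to a boronate oxygen and its phosphoryl oxygen to the formyl hydrogen) should deliver the propargyl group to one enantiotopic face of the aldehyde and so set the (R)-carbinol.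

Step 2
Reactants: 4 (R)-1-(furan-3-yl)but-3-yn-1-ol
Product: 5 (R)-tert-butyl{[1-(furan-3-yl)but-3-yn-1-yl]oxy}dimethylsilane
Conditions: TBSCl, imidazole, DMF, rt
Reagents that add atoms: tert-butyldimethylsilyl chloride, CC(C)(C)[Si](C)(C)Cl
Why: Imidazole-promoted silylation of a secondary alcohol masks the acidic OH before the organolithium and Grignard steps and does not touch the stereocentre.

Step 3
Reactants: 5 (R)-tert-butyl{[1-(furan-3-yl)but-3-yn-1-yl]oxy}dimethylsilane; 6 formaldehyde (used as dry paraformaldehyde)
Product: 8 (R)-5-(tert-butyldimethylsilyloxy)-5-(furan-3-yl)pent-2-yn-1-ol, via lithium acetylide 7 (not isolated)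
Conditions: n-BuLi, THF, –78 °C; then (CH2O)n, –78 °C → rt; sat. aq. NH4Cl
Reagents that add atoms: none
Why: Deprotonation of the terminal alkyne (far more acidic than any furan C–H) and 1,2-addition of the lithium acetylide to formaldehyde is the classical hydroxymethylation of an alkyne.

Step 4
Reactants: 9 (2E,6E)-farnesol
Product: 10 (2E,6E)-farnesal
Conditions: TEMPO (10 mol%), PhI(OAc)2, CH2Cl2, rt
Reagents that add atoms: none
Why: TEMPO/PhI(OAc)2 oxidation of a primary allylic alcohol stops at the aldehyde and is mild enough to keep the 2E geometry.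

Step 5
Reactants: 10 (2E,6E)-farnesal
Product: 11 (3E,7E)-4,8,12-trimethyltrideca-1,3,7,11-tetraene
Conditions: Ph3PCH3Br, n-BuLi, THF, 0 °C; then 10, –78 °C → rt
Reagents that add atoms: methyltriphenylphosphonium bromide, C[P+](c1ccccc1)(c1ccccc1)c1ccccc1.[Br-]
Why: Wittig methylenation of the enal with the unstabilised ylide adds the one extra carbon as a terminal vinyl group and leaves the trisubstituted alkenes alone.

Step 6
Reactants: 11 (3E,7E)-4,8,12-trimethyltrideca-1,3,7,11-tetraene
Product: 13 (3E,7E)-4,8,12-trimethyltrideca-3,7,11-trien-1-ol (homofarnesol), via B-homofarnesyl-9-BBN 12 (not isolated)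
Conditions: 9-BBN, THF, 0 °C → rt; then 3 M NaOH, 30% H2O2, 0 °C → rt
Reagents that add atoms: hydrogen peroxide, OO
Why: Hydroboration–oxidation with the bulky borane is selective for the only monosubstituted alkene and places boron on the terminal carbon (anti-Markovnikov), and alkaline peroxide then gives the primary alcohol with the 3E alkene intact.

Step 7
Reactants: 13 (3E,7E)-homofarnesol
Product: 15 (3E,7E)-homofarnesyl bromide, via homofarnesyl mesylate 14 (not isolated)
Conditions: MsCl, Et3N, CH2Cl2, –10 °C; then LiBr, THF, 50 °C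
Reagents that add atoms: lithium bromide, [Li+].[Br-]
Why: Mesylation followed by SN2 displacement with bromide converts the primary homoallylic alcohol into the bromide, and no allylic transposition is possible because the leaving group is not allylic.

Step 8
Reactants: 15 (3E,7E)-homofarnesyl bromide
Product: 16 (3E,7E)-homofarnesylmagnesium bromide (titrated ether solution)
Conditions: Mg turnings (I2-activated), Et2O, rt
Reagents that add atoms: magnesium, [Mg]
Why: Insertion of magnesium into the primary C–Br bond (Grignard formation) should keep the 3E geometry, because closure of this homoallylic reagent to a cyclopropylcarbinyl isomer would create a tertiary carbanion and is not expected at room temperature.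

Step 9
Reactants: 8 (R)-5-(tert-butyldimethylsilyloxy)-5-(furan-3-yl)pent-2-yn-1-ol; 16 (3E,7E)-homofarnesylmagnesium bromide
Product: 19 (2E,5R)-5-(tert-butyldimethylsilyloxy)-5-(furan-3-yl)-2-[(3E,7E)-4,8,12-trimethyltrideca-3,7,11-trien-1-yl]pent-2-en-1-ol, via bromomagnesium alkoxide 17 (not isolated), via chelated alkenylmagnesium 18 (not isolated)
Conditions: EtMgBr (1.0 equiv), Et2O, 0 °C; then 16 (3 equiv), CuI (10 mol%), Et2O, –10 °C → rt; sat. aq. NH4Cl
Reagents that add atoms: none
Why: The propargylic OH is first converted into its bromomagnesium alkoxide 17; the alkylcopper/magnesium species formed from 16 and CuI then transfers the homofarnesyl group to alkyne carbon C2 (the carbon bearing CH2O) while magnesium becomes bound to C3 on the opposite side, because only this arrangement lets the alkoxide oxygen hold the alkenyl metal in the five-membered O–C1–C2=C3–Mg ring of 18, and protonolysis with retention then replaces Mg by H. The closest known reaction type is the copper-catalysed, hydroxyl-directed anti-carbomagnesiation of 2-alkyn-1-ols by alkyl Grignard reagents, used here at the demanding end of its range (internal alkyne, unactivated primary alkyl group). No ring of the product is closed; the only cycle is the transient oxamagnesacycle, formed by O–Mg chelation and opened on work-up. No stereocentre is created and the (R)-carbinol, which carries no acidic hydrogen and lies two carbons from the reacting alkyne, is not touched; what is set is the alkene geometry, since Mg cis to CH2O forces the new chain trans to it, so that after protonation H is cis to CH2OH and the chain is cis to the CH2–CH(OSi) arm as in the target. The step needs delivery of the chain to C2 and not C3, and anti and not syn addition, and both are secured by the propargylic magnesium alkoxide; the silyl ether oxygen on the other flank can chelate magnesium only at the same carbon C3, and the furan, the silyl ether and the chain alkenes are inert to the reagents.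

Step 10
Reactants: 19 silyl-protected furyl allylic alcohol
Product: 20 (1R,3E,7E,11E)-1-(furan-3-yl)-4-(hydroxymethyl)-8,12,16-trimethylheptadeca-3,7,11,15-tetraen-1-ol (furyl diol)
Conditions: Bu4NF, THF, 0 °C → rt
Reagents that add atoms: none
Why: Fluoride-induced desilylation, driven by the strong Si–F bond, frees the carbinol without the acid that a furyl carbinol would not tolerate, and it leaves the alkenes and the stereocentre alone.

Step 11
Reactants: 20 furyl diol
Product: 22 5-hydroxy-4-substituted furan-2(5H)-one (γ-hydroxybutenolide, hemiacetal carbon as a mixture of epimers), via furan endoperoxide 21 (not isolated)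
Conditions: O2, hν (visible), rose bengal (cat.), i-Pr2NEt, CH2Cl2 (trace MeOH), –78 °C; stopped as soon as 20 is consumed
Reagents that add atoms: oxygen, O=O
Why: Singlet oxygen should add (4+2) to the electron-rich furan much faster than it undergoes ene reaction with the trisubstituted alkenes at –78 °C, and the hindered amine removes the less hindered bridgehead hydrogen at furan C5 (Kornblum–DeLaMare-type fragmentation of the endoperoxide), so the lactone carbonyl should end on the carbon remote from the carbinol substituent.

Step 12
Reactants: 22 γ-hydroxybutenolide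
Product: 24 hippolide C, via sodium hydroxy enoate 23 (not isolated)
Conditions: NaBH4, EtOH, 0 °C; then 1 M HCl to pH 2, rt
Reagents that add atoms: none
Why: The hydroxybutenolide is in equilibrium with its ring-opened (Z)-formyl acrylate, whose aldehyde is reduced chemoselectively by borohydride, and acidification lactonises the resulting (E)-4-hydroxy-2-enoate to the butenolide, which removes the epimeric hemiacetal centre and leaves the (R)-carbinol unchanged.

**Compound list**
1 | 3-furaldehyde | O=Cc1ccoc1 | starting material
2 | allenylboronic acid pinacol ester | C=C=CB1OC(C)(C)C(C)(C)O1 | starting material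
3 | pinacol borate ester of (R)-1-(furan-3-yl)but-3-yn-1-ol | C#CC[C@@H](OB1OC(C)(C)C(C)(C)O1)c1ccoc1 | intermediate
4 | (R)-1-(furan-3-yl)but-3-yn-1-ol | C#CC[C@@H](O)c1ccoc1 | intermediate
5 | (R)-tert-butyl{[1-(furan-3-yl)but-3-yn-1-yl]oxy}dimethylsilane | C#CC[C@@H](O[Si](C)(C)C(C)(C)C)c1ccoc1 | intermediate
6 | formaldehyde (as paraformaldehyde) | C=O | starting material
7 | lithium acetylide of 5 | [Li]C#CC[C@@H](O[Si](C)(C)C(C)(C)C)c1ccoc1 | intermediate
8 | (R)-5-(tert-butyldimethylsilyloxy)-5-(furan-3-yl)pent-2-yn-1-ol | OCC#CC[C@@H](O[Si](C)(C)C(C)(C)C)c1ccoc1 | intermediate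
9 | (2E,6E)-farnesol | CC(C)=CCC/C(C)=C/CC/C(C)=C/CO | starting material
10 | (2E,6E)-farnesal | CC(C)=CCC/C(C)=C/CC/C(C)=C/C=O | intermediate
11 | (3E,7E)-4,8,12-trimethyltrideca-1,3,7,11-tetraene | CC(C)=CCC/C(C)=C/CC/C(C)=C/C=C | intermediate
12 | 9-[(3E,7E)-4,8,12-trimethyltrideca-3,7,11-trien-1-yl]-9-borabicyclo[3.3.1]nonane | CC(C)=CCC/C(C)=C/CC/C(C)=C/CCB1C2CCCC1CCC2 | intermediate
13 | (3E,7E)-homofarnesol | CC(C)=CCC/C(C)=C/CC/C(C)=C/CCO | intermediate
14 | (3E,7E)-homofarnesyl methanesulfonate | CC(C)=CCC/C(C)=C/CC/C(C)=C/CCOS(C)(=O)=O | intermediate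
15 | (3E,7E)-homofarnesyl bromide | CC(C)=CCC/C(C)=C/CC/C(C)=C/CCBr | intermediate
16 | (3E,7E)-homofarnesylmagnesium bromide | CC(C)=CCC/C(C)=C/CC/C(C)=C/CC[Mg]Br | intermediate
17 | bromomagnesium alkoxide of 8 | Br[Mg]OCC#CC[C@@H](O[Si](C)(C)C(C)(C)C)c1ccoc1 | intermediate
18 | 2,5-dihydro-1,2-oxamagnesole chelate (4-homofarnesyl, 3-[(R)-2-silyloxy-2-(furan-3-yl)ethyl]) | CC(C)=CCC/C(C)=C/CC/C(C)=C/CCC1=C(C[C@@H](O[Si](C)(C)C(C)(C)C)c2ccoc2)[Mg]OC1 | intermediate
19 | (2E,5R)-5-(tert-butyldimethylsilyloxy)-5-(furan-3-yl)-2-[(3E,7E)-4,8,12-trimethyltrideca-3,7,11-trien-1-yl]pent-2-en-1-ol | CC(C)=CCC/C(C)=C/CC/C(C)=C/CC/C(=C\C[C@@H](O[Si](C)(C)C(C)(C)C)c1ccoc1)CO | intermediate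
20 | (1R,3E,7E,11E)-1-(furan-3-yl)-4-(hydroxymethyl)-8,12,16-trimethylheptadeca-3,7,11,15-tetraen-1-ol | CC(C)=CCC/C(C)=C/CC/C(C)=C/CC/C(=C\C[C@@H](O)c1ccoc1)CO | intermediate
21 | 2,5-endoperoxide of furan 20 (2,3,7-trioxabicyclo[2.2.1]hept-5-ene, substituted at C5) | CC(C)=CCC/C(C)=C/CC/C(C)=C/CC/C(=C\C[C@@H](O)C1=CC2OOC1O2)CO | intermediate
22 | 5-hydroxy-4-[(1R,3E,7E,11E)-1-hydroxy-4-(hydroxymethyl)-8,12,16-trimethylheptadeca-3,7,11,15-tetraen-1-yl]furan-2(5H)-one | CC(C)=CCC/C(C)=C/CC/C(C)=C/CC/C(=C\C[C@@H](O)C1=CC(=O)OC1O)CO | intermediate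
23 | sodium (E)-4-hydroxy-3-[(1R)-1-hydroxyalkenyl]but-2-enoate (ring-opened, reduced form of 22) | CC(C)=CCC/C(C)=C/CC/C(C)=C/CC/C(=C\C[C@@H](O)/C(CO)=C/C(=O)[O-])CO.[Na+] | intermediate
24 | hippolide C | CC(C)=CCC/C(C)=C/CC/C(C)=C/CC/C(=C\C[C@@H](O)C1=CC(=O)OC1)CO | target

**Step count**
Total: 12 steps. Longest linear sequence: 9 steps (farnesol 9 to hippolide C 24, steps 4–12); the furan branch is 3 steps before the union.

**Steps most likely to fail, and fallbacks**

1. Step 9. Alkyl transfer to the internal alkyne may be slower than β-hydride loss from the alkylcopper intermediate, so that reduction of the alkyne or plain recovery of the alkynol takes over, and some delivery to C3 may intrude. The fallback forms the same C(sp2)–CH2 bond by cross-coupling and sets out from 8. Hydroxyl-directed ruthenium-catalysed trans-hydrostannation (Bu3SnH, [Cp*RuCl]4 cat., CH2Cl2, rt) should place tin on the carbon next to the free OH and hydrogen on C3 on the opposite side, giving (R,Z)-5-(tert-butyldimethylsilyloxy)-5-(furan-3-yl)-2-(tributylstannyl)pent-2-en-1-ol F1. Iododestannylation with retention (I2, CH2Cl2, 0 °C) gives (R,Z)-5-(tert-butyldimethylsilyloxy)-5-(furan-3-yl)-2-iodopent-2-en-1-ol F2. B-alkyl Suzuki–Miyaura coupling of F2 with borane 12 (made from 11 and 9-BBN as in step 6 and used without oxidation; Pd(dppf)Cl2, AsPh3, Cs2CO3, DMF/THF/H2O, rt) keeps the alkene geometry and comes back to the route at 19.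

2. Step 11. Ene oxygenation of the four trisubstituted alkenes may compete if the furan oxidation is slow (the amine also quenches singlet oxygen), and proton abstraction at the wrong bridgehead would give the regioisomeric hydroxybutenolide. The fallback lets a silicon substituent fix the regiochemistry and sets out from 1. In-situ protection of the aldehyde as its lithium morpholide adduct, lithiation at C5 with sec-BuLi and quenching with Me3SiCl gives 5-(trimethylsilyl)furan-3-carbaldehyde F3. The operations of steps 1, 2, 3 and 9 are then repeated: with 2 to (R)-1-[5-(trimethylsilyl)furan-3-yl]but-3-yn-1-ol F4, silylation to its tert-butyldimethylsilyl ether F5, hydroxymethylation with 6 to (R)-5-(tert-butyldimethylsilyloxy)-5-[5-(trimethylsilyl)furan-3-yl]pent-2-yn-1-ol F6, and carbomagnesiation with 16 to the 5-trimethylsilylfuryl analogue of 19 F7. The silyl ether is cleaved with pyridine-buffered HF·pyridine (THF, 0 °C), which should leave the furyl C–Si bond in place, to give the 5-trimethylsilylfuryl diol F8. Photooxygenation of F8 without amine (O2, hν, rose bengal, CH2Cl2/MeOH, –78 °C) proceeds by silyl migration to the peroxide oxygen, so the silicon-bearing carbon becomes the carboxyl carbon; it is also faster than the oxidation of the parent furan. The fallback comes back to the route at 22.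

3. Step 1. Facial discrimination may be insufficient for the small, electron-rich heteroaryl aldehyde, or uncatalysed background addition may erode the enantiomeric purity. The fallback resolves the racemate and sets out from 1. Barbier propargylation (propargyl bromide, Zn, THF/sat. aq. NH4Cl) gives racemic 1-(furan-3-yl)but-3-yn-1-ol F9. Lipase-catalysed acylation (Candida antarctica lipase B or Amano lipase PS, vinyl acetate, MTBE, rt) should, by the empirical size rule for secondary carbinols, acylate the (R)-enantiomer faster and give (R)-1-(furan-3-yl)but-3-yn-1-yl acetate F10, which is separated from the unreacted (S)-1-(furan-3-yl)but-3-yn-1-ol F11. Methanolysis of F10 (K2CO3, MeOH, rt) comes back to the route at 4.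

**Further compounds**
F1 | step 9 | (R,Z)-5-(tert-butyldimethylsilyloxy)-5-(furan-3-yl)-2-(tributylstannyl)pent-2-en-1-ol | CCCC[Sn](CCCC)(CCCC)/C(=C\C[C@@H](O[Si](C)(C)C(C)(C)C)c1ccoc1)CO
F2 | step 9 | (R,Z)-5-(tert-butyldimethylsilyloxy)-5-(furan-3-yl)-2-iodopent-2-en-1-ol | I/C(=C\C[C@@H](O[Si](C)(C)C(C)(C)C)c1ccoc1)CO
F3 | step 11 | 5-(trimethylsilyl)furan-3-carbaldehyde | O=Cc1coc([Si](C)(C)C)c1
F4 | step 11 | (R)-1-[5-(trimethylsilyl)furan-3-yl]but-3-yn-1-ol | C#CC[C@@H](O)c1coc([Si](C)(C)C)c1
F5 | step 11 | tert-butyldimethylsilyl ether of F4 | C#CC[C@@H](O[Si](C)(C)C(C)(C)C)c1coc([Si](C)(C)C)c1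
F6 | step 11 | (R)-5-(tert-butyldimethylsilyloxy)-5-[5-(trimethylsilyl)furan-3-yl]pent-2-yn-1-ol | OCC#CC[C@@H](O[Si](C)(C)C(C)(C)C)c1coc([Si](C)(C)C)c1
F7 | step 11 | 5-trimethylsilylfuryl analogue of 19 | CC(C)=CCC/C(C)=C/CC/C(C)=C/CC/C(=C\C[C@@H](O[Si](C)(C)C(C)(C)C)c1coc([Si](C)(C)C)c1)CO
F8 | step 11 | 5-trimethylsilylfuryl diol (analogue of 20) | CC(C)=CCC/C(C)=C/CC/C(C)=C/CC/C(=C\C[C@@H](O)c1coc([Si](C)(C)C)c1)CO
F9 | step 1 | racemic 1-(furan-3-yl)but-3-yn-1-ol | C#CCC(O)c1ccoc1
F10 | step 1 | (R)-1-(furan-3-yl)but-3-yn-1-yl acetate | C#CC[C@@H](OC(C)=O)c1ccoc1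
F11 | step 1 | (S)-1-(furan-3-yl)but-3-yn-1-ol | C#CC[C@H](O)c1ccoc1
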